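## The problem

Target 32 is a cyclohexane substituted on five of its six carbons and trans-fused along C6–C7 to an α-methylene-γ-butyrolactone; O8 is esterified with (2R)-3-hydroxy-2-methylpropanoic acid. The numbering used throughout is: C10 quaternary with methyl C14 and vinyl C1=C2, C9 methylene, C8 acyloxy, C7 bearing C11 with methylene C13 and carbonyl C12, C6 lactone oxygen, C5 bearing C4 with methylene C3 and hydroxymethyl C15. The four contiguous methine centres C5–C8 are all-trans and all equatorial, while C10 holds its vinyl group cis to the C4 branch on C5; a chair union of two E alkenes would give the opposite arrangement, so the C5/C10 pair needs a deliberate solution. C5 and C10 have no neighbour to lean on and must be set together and absolutely; C6 can then follow from C5 (Felkin–Anh), and C7 and C8 from C6 and a defined alkene geometry if the ring closes through a chair; the side-chain centre comes from the chiral pool. O6 and O8 are both 1,4 to C12, so either can close a five-membered lactone and either can carry the ester, and the order in which they are unmasked decides the constitution. The α-methylene lactone (a base-labile Michael acceptor), the C8 ester with its epimerisable α-centre and the primary allylic alcohol will not survive basic or strongly nucleophilic treatment, so the finish must be short and non-basic. The enabling feature is that C7 carries the acrylate unit (C11, C12, C13) between the oxygenated carbons C6 and C8 and is trans to both: this is the product pattern of a γ-oxygenated 2-(borylmethyl)acrylate adding through C7 to a C8 aldehyde, and because C8 is tied to C6 through C9, C10 and C5 the same bond closes the ring.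

## Retrosynthesis

**32 ⇒ 30.** The O6–C12 lactone bond and the three O–Si bonds are cut last. With O8 already acylated in 30, only O6 can lactonise once it is freed, so the lactone/ester regiochemistry is fixed by the order of events and not by a selectivity. The forward step has to desilylate and lactonise under acidic, non-basic conditions.

**30 ⇒ 25 + 28.** The ester C–O bond at O8 is cut, which removes one stereocentre and the whole side chain. Acid 28 comes from the Roche ester 26 through 27. Placing the acylation here is preferred to a late differentiation of a 6,8-diol because in 25 the only free hydroxyl is O8. The forward step must acylate a hindered secondary alcohol faster than that alcohol can attack the neighbouring methyl acrylate.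

**25 ⇒ 23 (key disconnection).** The C7–C8 bond is cut, opening the carbocycle to the ω-formyl (Z)-2-(borylmethyl)enoate 23.
- The neighbouring cut C6–C7 would put the aldehyde on the branched C6 and deliver O6, not O8, as the free hydroxyl.
- A cut at C5–C10 inside the ring offers no comparable stereospecific closure.
- Cutting C7–C8 uses an unhindered CH2–CHO electrophile, frees O8 while O6 stays silylated, and brings in the complete acrylate.
- The precursor is acyclic with three stereocentres (C5, C6, C10) in place of five.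
- The forward reaction must transmit the alkene geometry into trans C7/C8 and let C6 direct C7.

**23 ⇒ 22 ⇒ 21 ⇒ 19.** The C8 aldehyde is traced to a PMB-protected alcohol (21) through alcohol 22. A PMB ether is preferred to an acetal because the Lewis-acidic bromoborane of the Claisen step could ionise an acetal. The C11–C13 bond and the C7–H bond are then cut together: syn-hydroalumination of ynoate 19 and alkylation with an iodomethylboronate. This reduces the trisubstituted alkene to an alkyne with no geometry to control, and the geometry needed later is created by a stereospecific addition.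

**19 ⇒ 18 ⇒ 15 + 16.** The C6–C7 bond is cut to aldehyde 15 and methyl propiolate 16. Adding the three-carbon unit in the right oxidation state avoids a separate carboxylation. The forward addition has to be Felkin-selective, for which the quaternary C10 serves as the large group.

**15 ⇒ 14 ⇒ 13 ⇒ 11.** After adjusting the oxidation level (alcohol 14, acid 13), the C5–C10 bond is cut by an Ireland–Claisen transform to allylic ester 11, through boron ketene acetal 12. This is the only disconnection that forms the quaternary centre and its neighbour in one stereodefined event. The precursor has no stereocentre. The forward reaction needs the E alkene, the enolate geometry with C4 cis to O–B, and an external chiral controller on boron.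

**11 ⇒ 9 + 5.** The ester bond is cut.
- Acid 9 comes from 4-methyl hydrogen itaconate 6 by chemoselective reduction (7), silylation (8) and saponification.
- Alcohol 5 comes from but-3-yn-1-ol 1 through PMB ether 2 by carboalumination–hydroxymethylation (through 3 and 4). This is preferred to olefination of a methyl ketone because it gives the E alkene as a single isomer.

## Roads not taken

**Alternative 1:** The cut is through C10–C1 and C5–C4. In the forward direction, irradiation (350 nm) of silyloxy enone A1 with propargyl silyl ether A2 would give the cis-fused cyclobutene A3, and ethenolysis would then turn the C1=C4 bond into the two terminal alkenes.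
- Merits: one step creates quaternary C10 and C5, and the cis ring fusion enforces exactly the cis relationship of the C1 and C4 branches that the target needs. Absolute configuration comes from one inexpensive stereocentre (C8) and no stoichiometric chiral reagent is used. On the C5/C10 problem this road is shorter and surer than the Claisen of the chosen plan.
- Weak points: the required orientation (substituted alkyne carbon on the α-carbon C5) is not reliably predictable for monosubstituted alkynes. Facial control from the remote C8 silyloxy group is only moderate, and cyclobutene photoproducts can react further under irradiation. After A3, C7 is still unfunctionalised: the acrylate would have to be introduced α to the C6 ketone and β to the C8 silyloxy group, so any C7 enolate invites β-elimination of O8. C6 and C7 would then have to be set by substrate control in separate steps.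
- Comparison: the chosen plan sets against the brevity of A3 that the ring, C7, C8 and the complete acrylate arise in one chair-controlled step and that no β-oxygenated ketone enolate is ever formed.

**Alternative 2:** The cut is through O6–C12 and C12–C11. In the forward direction PdCl2 with thiourea under carbon monoxide would convert the trans-2-ethynyl alcohol A4 into the bis-silylated lactone A5, one desilylation from the target.
- Merits: the lactone is made last from an alkyne, so no acrylate ester ever sits beside a free C8 hydroxyl and wrong-way lactonisation, the main chemoselectivity worry of the chosen plan, cannot occur. The Michael acceptor exists only in the last two compounds. In this respect the road is better.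
- Weak points: the key step builds no ring bond and no stereocentre. A4 already contains the whole cyclohexane, all five ring stereocentres and a trans ethynyl group between two oxygenated carbons, for which a separate solution is still needed. Palladium hydride species under carbon monoxide could engage the vinyl and 1,1-disubstituted alkenes, and the free C6 hydroxyl next to the C8 ester is open to acyl migration.
- Comparison: the chosen plan sets against the cleaner endgame that its key step solves ring construction and two stereocentres, and that its lactonisation risk is handled by the order of events (borate, then acylation).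

**Alternative 3:** The cut is at C9–C10. In the forward direction methylaluminium bis(4-bromo-2,6-di-tert-butylphenoxide) would open cycloheptene oxide A6 at C10 and C9 would migrate from C1 to C10, giving the ring-contracted aldehyde A7.
- Merits: quaternary C10 is formed stereospecifically (migration anti to the departing oxygen), independent of any enolate geometry. The lactone ring and the C6–C8 centres are already in place. For C10 alone this is in principle more secure than the Claisen step.
- Weak points: A6 requires a cycloheptene with four stereocentres, a trans-fused lactone and a face-selective epoxidation. Hydride shift to a ketone competes with ring contraction, and the Lewis acid has a lactone and a ketone to bind. After A7 three methylenations remain (the C1 aldehyde, the C4 ketone beside epimerisable C5, and the lactone α-position), besides the exchange of the C8 silyl ether for the side chain.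
- Comparison: the chosen plan sets against the stereospecific C10 of A7 that its Claisen step fixes C5 as well and that all three alkenes are carried in their final form from early on.

Key step: step 15

Abbreviations in names: TBS = tert-butyldimethylsilyl; TBDPS = tert-butyldiphenylsilyl; PMB = 4-methoxybenzyl; Bpin = 4,4,5,5-tetramethyl-1,3,2-dioxaborolan-2-yl.

Assumption: the (S,S)-configured diazaborolidine bromide is taken to deliver the (2R,3R)-acid 13, by analogy with its behaviour on simple E-allyl esters; if the sense of induction proves opposite, the (R,R)-reagent from the antipodal diamine is used and nothing else changes.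

## Route

Step 1
Reactants: 1 but-3-yn-1-ol
Product: 2 1-[(but-3-yn-1-yloxy)methyl]-4-methoxybenzene
Conditions: NaH, 4-methoxybenzyl chloride, Bu4NI (cat.), THF/DMF, 0 °C to rt
Reagents that add atoms: 4-methoxybenzyl chloride, COc1ccc(CCl)cc1
Why: Williamson etherification; the alkoxide forms far ahead of the acetylide, so O-alkylation is the only pathway expected.

Step 2
Reactants: 2 1-[(but-3-yn-1-yloxy)methyl]-4-methoxybenzene
Product: 5 (2E)-5-[(4-methoxybenzyl)oxy]-3-methylpent-2-en-1-ol, via alkenyldimethylalane 3 (not isolated), via lithium alanate 4 (not isolated)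
Conditions: AlMe3, Cp2ZrCl2 (cat.), CH2Cl2, 0 °C to rt; then n-BuLi, THF, −78 °C; (CH2O)n, −78 °C to rt
Reagents that add atoms: trimethylaluminium, C[Al](C)C; paraformaldehyde (as formaldehyde), C=O
Why: Zirconium-catalysed carboalumination (Negishi) adds CH3–Al syn across the terminal alkyne with aluminium at the terminus, and the derived alanate is hydroxymethylated with retention, so the methyl group ends cis to CH2OH (E alkene) as a single isomer.

Step 3
Reactants: 6 4-methyl hydrogen itaconate (4-methoxy-2-methylidene-4-oxobutanoic acid)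
Product: 7 methyl 3-(hydroxymethyl)but-3-enoate
Conditions: BH3·SMe2 (1 equiv), THF, −10 °C to rt; MeOH quench
Reagents that add atoms: none
Why: Chemoselective borane reduction: the free acid is reduced through its acyloxyborane far faster than the methyl ester, and one equivalent leaves no hydride for hydroboration of the alkene; the γ-hydroxy ester is silylated at once to forestall lactonisation.

Step 4
Reactants: 7 methyl 3-(hydroxymethyl)but-3-enoate
Product: 8 methyl 3-{[(TBDPS)oxy]methyl}but-3-enoate
Conditions: TBDPSCl, imidazole, CH2Cl2, 0 °C to rt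
Reagents that add atoms: tert-butyl(chloro)diphenylsilane, CC(C)(C)[Si](Cl)(c1ccccc1)c1ccccc1
Why: Standard silylation of a primary alcohol; TBDPS is chosen for O15 because it survives the Lewis-acidic and hydridic steps that follow and falls only to fluoride at the end.

Step 5
Reactants: 8 methyl 3-{[(TBDPS)oxy]methyl}but-3-enoate
Product: 9 3-{[(TBDPS)oxy]methyl}but-3-enoic acid
Conditions: LiOH, THF/H2O, 0 °C; then 1 M HCl to pH 3–4, 0 °C
Reagents that add atoms: lithium hydroxide, [Li+].[OH-]
Why: Saponification; hydroxide attacks the unhindered methyl ester faster than it deprotonates the α-carbon, and the carboxylate once formed resists α-deprotonation, so the alkene should stay out of conjugation.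

Step 6
Reactants: 9 3-{[(TBDPS)oxy]methyl}but-3-enoic acid; 5 (2E)-5-[(4-methoxybenzyl)oxy]-3-methylpent-2-en-1-ol
Product: 11 (2E)-5-[(4-methoxybenzyl)oxy]-3-methylpent-2-en-1-yl 3-{[(TBDPS)oxy]methyl}but-3-enoate, via O-acylisourea 10 (not isolated)
Conditions: DCC, 4-dimethylaminopyridine (cat.), CH2Cl2, 0 °C to rt
Reagents that add atoms: none
Why: Steglich esterification of a primary allylic alcohol; low temperature and only catalytic 4-dimethylaminopyridine keep the β,γ-unsaturated acyl group from drifting into conjugation.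

Step 7
Reactants: 11 (2E)-5-[(4-methoxybenzyl)oxy]-3-methylpent-2-en-1-yl 3-{[(TBDPS)oxy]methyl}but-3-enoate
Product: 13 (2R,3R)-2-{3-[(TBDPS)oxy]prop-1-en-2-yl}-3-{2-[(PMB)oxy]ethyl}-3-methylpent-4-enoic acid, via boron ketene acetal 12 (not isolated)
Conditions: (4S,5S)-2-bromo-1,3-bis{[3,5-bis(trifluoromethyl)phenyl]sulfonyl}-4,5-diphenyl-1,3,2-diazaborolidine [from the (S,S)-bis-sulfonamide and BBr3, CH2Cl2], i-Pr2NEt, CH2Cl2, −78 °C then 4 °C; aq. work-up
Reagents that add atoms: none
Why: Boron-mediated enantioselective Ireland–Claisen rearrangement: amine-promoted enolisation in CH2Cl2 gives the Z(O) boron ketene acetal 12 (C4 cis to O–B), which undergoes the [3,3] shift through a chair with C4 and the C9 arm both equatorial, so that C4 ends syn to C9 and anti to C14 across the new C5–C10 bond (vinyl–C10–C5–C6 drawn zigzag). The C2-symmetric diazaborolidine shields one enolate face and so fixes the absolute configuration of C5 and C10 together.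

Step 8
Reactants: 13 (2R,3R)-2-{3-[(TBDPS)oxy]prop-1-en-2-yl}-3-{2-[(PMB)oxy]ethyl}-3-methylpent-4-enoic acid
Product: 14 (2R,3R)-2-{3-[(TBDPS)oxy]prop-1-en-2-yl}-3-{2-[(PMB)oxy]ethyl}-3-methylpent-4-en-1-ol
Conditions: LiAlH4, THF, 0 °C to rt
Reagents that add atoms: none
Why: LiAlH4 reduction of a carboxylic acid to the primary alcohol; the ethers and isolated alkenes are inert and neither stereocentre is touched.

Step 9
Reactants: 14 (2R,3R)-2-{3-[(TBDPS)oxy]prop-1-en-2-yl}-3-{2-[(PMB)oxy]ethyl}-3-methylpent-4-en-1-ol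
Product: 15 (2R,3R)-2-{3-[(TBDPS)oxy]prop-1-en-2-yl}-3-{2-[(PMB)oxy]ethyl}-3-methylpent-4-enal
Conditions: Dess–Martin periodinane, NaHCO3, CH2Cl2, 0 °C to rt
Reagents that add atoms: none
Why: Dess–Martin oxidation under bicarbonate buffer; C5–H is flanked by a quaternary carbon and so is slow to enolise, and the aldehyde is used without storage.

Step 10
Reactants: 15 (2R,3R)-2-{3-[(TBDPS)oxy]prop-1-en-2-yl}-3-{2-[(PMB)oxy]ethyl}-3-methylpent-4-enal; 16 methyl propiolate
Product: 18 methyl (4R,5R,6R)-5-{3-[(TBDPS)oxy]prop-1-en-2-yl}-4-hydroxy-6-{2-[(PMB)oxy]ethyl}-6-methyloct-7-en-2-ynoate, via lithium acetylide 17 (not isolated)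
Conditions: 16, LiN(SiMe3)2, THF, −78 °C; then 15, −78 °C; AcOH quench at −78 °C
Reagents that add atoms: none
Why: 1,2-Addition of a lithium acetylide under Felkin–Anh control: quaternary C10 lies anti to the incoming nucleophile, which passes H5 and not C4, giving the alcohol in which O6 and C4 are syn along the C10–C5–C6–C7 zigzag (4R). Low temperature keeps the unstable acetylide 17 intact and suppresses enolisation of 15.

Step 11
Reactants: 18 methyl (4R,5R,6R)-5-{3-[(TBDPS)oxy]prop-1-en-2-yl}-4-hydroxy-6-{2-[(PMB)oxy]ethyl}-6-methyloct-7-en-2-ynoate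
Product: 19 methyl (4R,5R,6R)-4-[(TBS)oxy]-5-{3-[(TBDPS)oxy]prop-1-en-2-yl}-6-{2-[(PMB)oxy]ethyl}-6-methyloct-7-en-2-ynoate
Conditions: TBSOTf, 2,6-lutidine, CH2Cl2, −78 to 0 °C
Reagents that add atoms: tert-butyldimethylsilyl trifluoromethanesulfonate, CC(C)(C)[Si](C)(C)OS(=O)(=O)C(F)(F)F
Why: Silylation with a silyl triflate and a hindered weak base, chosen because γ-hydroxy ynoates isomerise to γ-oxo enoates under stronger amines; this TBS group is the one meant to stay on O6 through ring closure and acylation.

Step 12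
Reactants: 19 methyl (4R,5R,6R)-4-[(TBS)oxy]-5-{3-[(TBDPS)oxy]prop-1-en-2-yl}-6-{2-[(PMB)oxy]ethyl}-6-methyloct-7-en-2-ynoate
Product: 21 methyl (2Z,4S,5R,6R)-4-[(TBS)oxy]-5-{3-[(TBDPS)oxy]prop-1-en-2-yl}-6-{2-[(PMB)oxy]ethyl}-6-methyl-2-[(Bpin)methyl]octa-2,7-dienoate, via α-alumino enoate 20 (not isolated)
Conditions: i-Bu2AlH, HMPA, THF, 0 °C; then ICH2Bpin, 0 °C to rt
Reagents that add atoms: 2-(iodomethyl)-4,4,5,5-tetramethyl-1,3,2-dioxaborolane, ICB1OC(C)(C)C(C)(C)O1
Why: Conjugate syn-hydroalumination of the ynoate by the i-Bu2AlH–HMPA complex puts aluminium on C11 and hydrogen on C7 cis to it; alkylation of vinylalane 20 with the iodomethylboronate proceeds with retention, so CH2Bpin ends trans to C6 (Z enoate). The HMPA-complexed hydride at 0 °C should leave the ester carbonyl, the silyl and PMB ethers and the isolated alkenes alone.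

Step 13
Reactants: 21 methyl (2Z,4S,5R,6R)-4-[(TBS)oxy]-5-{3-[(TBDPS)oxy]prop-1-en-2-yl}-6-{2-[(PMB)oxy]ethyl}-6-methyl-2-[(Bpin)methyl]octa-2,7-dienoate
Product: 22 methyl (2Z,4S,5R,6R)-4-[(TBS)oxy]-5-{3-[(TBDPS)oxy]prop-1-en-2-yl}-6-(2-hydroxyethyl)-6-methyl-2-[(Bpin)methyl]octa-2,7-dienoate
Conditions: DDQ, CH2Cl2/pH 7 buffer, 0 °C
Reagents that add atoms: none
Why: Oxidative cleavage of the PMB ether by DDQ (hydride abstraction, then hydrolysis of the oxocarbenium ion); the silyl ethers, the electron-poor allylboronate and the unactivated alkenes should not be oxidised.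

Step 14
Reactants: 22 methyl (2Z,4S,5R,6R)-4-[(TBS)oxy]-5-{3-[(TBDPS)oxy]prop-1-en-2-yl}-6-(2-hydroxyethyl)-6-methyl-2-[(Bpin)methyl]octa-2,7-dienoate
Product: 23 methyl (2Z,4S,5R,6R)-4-[(TBS)oxy]-5-{3-[(TBDPS)oxy]prop-1-en-2-yl}-6-methyl-6-(2-oxoethyl)-2-[(Bpin)methyl]octa-2,7-dienoate
Conditions: Dess–Martin periodinane, NaHCO3, CH2Cl2, 0 °C
Reagents that add atoms: none
Why: Dess–Martin oxidation of the primary alcohol; pinacol boronates tolerate the periodinane, and the aldehyde is taken on cold and at once because it carries its own nucleophile.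

Step 15
Reactants: 23 methyl (2Z,4S,5R,6R)-4-[(TBS)oxy]-5-{3-[(TBDPS)oxy]prop-1-en-2-yl}-6-methyl-6-(2-oxoethyl)-2-[(Bpin)methyl]octa-2,7-dienoate
Product: 25 methyl 2-[(1R,2R,3R,4R,6S)-2-[(TBS)oxy]-3-{3-[(TBDPS)oxy]prop-1-en-2-yl}-4-ethenyl-6-hydroxy-4-methylcyclohexyl]prop-2-enoate, via pinacol borate 24 (not isolated)
Conditions: PhMe (0.02 M), 60 °C; then aq. NaHCO3, rt
Reagents that add atoms: none
Why: Intramolecular allylboration: the aldehyde oxygen binds boron and C7 attacks C8 through a closed six-membered chair (B, O8, C8, C7, C11, C13) with allylic transposition, which moves the alkene to C11=C13 and leaves O8 as the pinacol borate 24, hydrolysed on work-up. The closest known reaction types are the thermal additions of 2-alkoxycarbonyl allylboronates to aldehydes and the cyclisations of ω-formyl allylboronates to trans-2-alkenylcyclohexanols. The cyclohexane closes by a 6-exo-trig attack on the carbonyl, the new ring adopting a chair trans-fused to the boron-containing chair. C8 is set relative to C7 by the alkene geometry: with C6 trans to CH2B, O8 and C11 both sit equatorial on the new ring and end trans. C7 is set by the existing centres: in the favoured chair the C6 silyloxy group and the C5 branch are equatorial and only the C10 vinyl group is axial, whereas attack on the other alkene face would force O6, C4 and C14 axial with a 1,3-diaxial O6/C14 clash. The step also needs chemoselectivity: thermal, acid-free conditions keep O8 masked as its borate so that it does not lactonise onto C12, and no Lewis acid is present to trigger a carbonyl-ene closure onto C4=C3. Pinacol allylboronates do not undergo 1,3-boron shifts at this temperature, so the Z geometry should be transmitted intact.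

Step 16
Reactants: 26 methyl (2R)-3-hydroxy-2-methylpropanoate
Product: 27 methyl (2R)-3-[(TBS)oxy]-2-methylpropanoate
Conditions: TBSCl, imidazole, CH2Cl2, 0 °C to rt
Reagents that add atoms: tert-butyl(chloro)dimethylsilane, CC(C)(C)[Si](C)(C)Cl
Why: Silylation of the primary alcohol of the Roche ester; the α-stereocentre is not involved.

Step 17
Reactants: 27 methyl (2R)-3-[(TBS)oxy]-2-methylpropanoate
Product: 28 (2R)-3-[(TBS)oxy]-2-methylpropanoic acid
Conditions: LiOH, THF/MeOH/H2O, 0 °C to rt; then 1 M HCl to pH 4, 0 °C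
Reagents that add atoms: lithium hydroxide, [Li+].[OH-]
Why: Saponification under mild conditions that spare primary TBS ethers and the α-stereocentre of 2-methyl-3-silyloxypropanoates.

Step 18
Reactants: 28 (2R)-3-[(TBS)oxy]-2-methylpropanoic acid; 25 methyl 2-[(1R,2R,3R,4R,6S)-2-[(TBS)oxy]-3-{3-[(TBDPS)oxy]prop-1-en-2-yl}-4-ethenyl-6-hydroxy-4-methylcyclohexyl]prop-2-enoate
Product: 30 (1S,2R,3R,4R,5R)-3-[(TBS)oxy]-4-{3-[(TBDPS)oxy]prop-1-en-2-yl}-5-ethenyl-2-(3-methoxy-3-oxoprop-1-en-2-yl)-5-methylcyclohexyl (2R)-3-[(TBS)oxy]-2-methylpropanoate, via mixed anhydride 29 (not isolated)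
Conditions: 2,4,6-trichlorobenzoyl chloride, Et3N, THF, rt; then 25, 4-dimethylaminopyridine, PhMe, rt
Reagents that add atoms: none
Why: Yamaguchi esterification: 4-dimethylaminopyridine attacks mixed anhydride 29 at the less hindered carbonyl and the acylpyridinium acylates the hindered equatorial C8 hydroxyl. Acylation by an activated donor should outrun lactonisation of O8 onto the methyl acrylate, and the conditions are not basic enough to form a ketene, so the α-stereocentre is kept.

Step 19
Reactants: 30 (1S,2R,3R,4R,5R)-3-[(TBS)oxy]-4-{3-[(TBDPS)oxy]prop-1-en-2-yl}-5-ethenyl-2-(3-methoxy-3-oxoprop-1-en-2-yl)-5-methylcyclohexyl (2R)-3-[(TBS)oxy]-2-methylpropanoate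
Product: 32 (3aR,4S,6R,7R,7aR)-6-ethenyl-7-(3-hydroxyprop-1-en-2-yl)-6-methyl-3-methylidene-2-oxooctahydro-1-benzofuran-4-yl (2R)-3-hydroxy-2-methylpropanoate, via triol methyl ester 31 (not isolated)
Conditions: HF·pyridine, pyridine, THF, 0 °C to rt; then p-toluenesulfonic acid monohydrate (cat.), CH2Cl2, rt
Reagents that add atoms: none
Why: Fluoride cleavage of all three silyl ethers under acidic conditions, then acid-catalysed transesterification of the freed C6 hydroxyl with the neighbouring methyl acrylate (5-exo-trig lactonisation to the trans-fused lactone). O8 is already acylated, so the lactone can only form towards O6; basic fluoride sources are avoided because they would invite acyl migration and conjugate addition to the methylene lactone.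

## Compound list

1 | but-3-yn-1-ol | C#CCCO | starting material
2 | 1-[(but-3-yn-1-yloxy)methyl]-4-methoxybenzene | C#CCCOCc1ccc(OC)cc1 | intermediate
3 | dimethyl{(1E)-4-[(4-methoxybenzyl)oxy]-2-methylbut-1-en-1-yl}alane | C[Al](C)/C=C(\C)CCOCc1ccc(OC)cc1 | intermediate
4 | lithium butyl(dimethyl){(1E)-4-[(4-methoxybenzyl)oxy]-2-methylbut-1-en-1-yl}aluminate | [Li+].CCCC[Al-](C)(C)/C=C(\C)CCOCc1ccc(OC)cc1 | intermediate
5 | (2E)-5-[(4-methoxybenzyl)oxy]-3-methylpent-2-en-1-ol | OC/C=C(\C)CCOCc1ccc(OC)cc1 | intermediate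
6 | 4-methyl hydrogen itaconate (4-methoxy-2-methylidene-4-oxobutanoic acid) | C=C(CC(=O)OC)C(=O)O | starting material
7 | methyl 3-(hydroxymethyl)but-3-enoate | C=C(CO)CC(=O)OC | intermediate
8 | methyl 3-{[(tert-butyldiphenylsilyl)oxy]methyl}but-3-enoate | C=C(CO[Si](c1ccccc1)(c1ccccc1)C(C)(C)C)CC(=O)OC | intermediate
9 | 3-{[(tert-butyldiphenylsilyl)oxy]methyl}but-3-enoic acid | C=C(CO[Si](c1ccccc1)(c1ccccc1)C(C)(C)C)CC(=O)O | intermediate
10 | O-acylisourea of 9 with N,N'-dicyclohexylcarbodiimide | C=C(CO[Si](c1ccccc1)(c1ccccc1)C(C)(C)C)CC(=O)OC(=NC1CCCCC1)NC1CCCCC1 | intermediate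
11 | (2E)-5-[(4-methoxybenzyl)oxy]-3-methylpent-2-en-1-yl 3-{[(tert-butyldiphenylsilyl)oxy]methyl}but-3-enoate | C=C(CO[Si](c1ccccc1)(c1ccccc1)C(C)(C)C)CC(=O)OC/C=C(\C)CCOCc1ccc(OC)cc1 | intermediate
12 | boron ketene acetal of 11 with C4 cis to O–B, boron being part of the (4S,5S)-1,3-bis{[3,5-bis(trifluoromethyl)phenyl]sulfonyl}-4,5-diphenyl-1,3,2-diazaborolidin-2-yl group | C=C(CO[Si](c1ccccc1)(c1ccccc1)C(C)(C)C)/C=C(\OB1N(S(=O)(=O)c2cc(C(F)(F)F)cc(C(F)(F)F)c2)[C@@H](c2ccccc2)[C@H](c2ccccc2)N1S(=O)(=O)c1cc(C(F)(F)F)cc(C(F)(F)F)c1)OC/C=C(\C)CCOCc1ccc(OC)cc1 | intermediate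
13 | (2R,3R)-2-{3-[(tert-butyldiphenylsilyl)oxy]prop-1-en-2-yl}-3-{2-[(4-methoxybenzyl)oxy]ethyl}-3-methylpent-4-enoic acid | C=C[C@@](C)(CCOCc1ccc(OC)cc1)[C@H](C(=C)CO[Si](c1ccccc1)(c1ccccc1)C(C)(C)C)C(=O)O | intermediate
14 | (2R,3R)-2-{3-[(tert-butyldiphenylsilyl)oxy]prop-1-en-2-yl}-3-{2-[(4-methoxybenzyl)oxy]ethyl}-3-methylpent-4-en-1-ol | C=C[C@@](C)(CCOCc1ccc(OC)cc1)[C@H](C(=C)CO[Si](c1ccccc1)(c1ccccc1)C(C)(C)C)CO | intermediate
15 | (2R,3R)-2-{3-[(tert-butyldiphenylsilyl)oxy]prop-1-en-2-yl}-3-{2-[(4-methoxybenzyl)oxy]ethyl}-3-methylpent-4-enal | C=C[C@@](C)(CCOCc1ccc(OC)cc1)[C@H](C(=C)CO[Si](c1ccccc1)(c1ccccc1)C(C)(C)C)C=O | intermediate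
16 | methyl propiolate (methyl prop-2-ynoate) | C#CC(=O)OC | starting material
17 | lithium 3-methoxy-3-oxoprop-1-yn-1-ide (lithium acetylide of 16) | [Li]C#CC(=O)OC | intermediate
18 | methyl (4R,5R,6R)-5-{3-[(tert-butyldiphenylsilyl)oxy]prop-1-en-2-yl}-4-hydroxy-6-{2-[(4-methoxybenzyl)oxy]ethyl}-6-methyloct-7-en-2-ynoate | C=C[C@@](C)(CCOCc1ccc(OC)cc1)[C@H](C(=C)CO[Si](c1ccccc1)(c1ccccc1)C(C)(C)C)[C@@H](O)C#CC(=O)OC | intermediate
19 | methyl (4R,5R,6R)-4-[(tert-butyldimethylsilyl)oxy]-5-{3-[(tert-butyldiphenylsilyl)oxy]prop-1-en-2-yl}-6-{2-[(4-methoxybenzyl)oxy]ethyl}-6-methyloct-7-en-2-ynoate | C=C[C@@](C)(CCOCc1ccc(OC)cc1)[C@H](C(=C)CO[Si](c1ccccc1)(c1ccccc1)C(C)(C)C)[C@@H](O[Si](C)(C)C(C)(C)C)C#CC(=O)OC | intermediate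
20 | methyl (2E,4R,5R,6R)-2-[bis(2-methylpropyl)alumanyl]-4-[(tert-butyldimethylsilyl)oxy]-5-{3-[(tert-butyldiphenylsilyl)oxy]prop-1-en-2-yl}-6-{2-[(4-methoxybenzyl)oxy]ethyl}-6-methylocta-2,7-dienoate (C6 cis to the ester) | C=C[C@@](C)(CCOCc1ccc(OC)cc1)[C@H](C(=C)CO[Si](c1ccccc1)(c1ccccc1)C(C)(C)C)[C@@H](O[Si](C)(C)C(C)(C)C)/C=C(/[Al](CC(C)C)CC(C)C)C(=O)OC | intermediate
21 | methyl (2Z,4S,5R,6R)-4-[(tert-butyldimethylsilyl)oxy]-5-{3-[(tert-butyldiphenylsilyl)oxy]prop-1-en-2-yl}-6-{2-[(4-methoxybenzyl)oxy]ethyl}-6-methyl-2-[(4,4,5,5-tetramethyl-1,3,2-dioxaborolan-2-yl)methyl]octa-2,7-dienoate | C=C[C@@](C)(CCOCc1ccc(OC)cc1)[C@H](C(=C)CO[Si](c1ccccc1)(c1ccccc1)C(C)(C)C)[C@@H](O[Si](C)(C)C(C)(C)C)/C=C(/CB1OC(C)(C)C(C)(C)O1)C(=O)OC | intermediate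
22 | methyl (2Z,4S,5R,6R)-4-[(tert-butyldimethylsilyl)oxy]-5-{3-[(tert-butyldiphenylsilyl)oxy]prop-1-en-2-yl}-6-(2-hydroxyethyl)-6-methyl-2-[(4,4,5,5-tetramethyl-1,3,2-dioxaborolan-2-yl)methyl]octa-2,7-dienoate | C=C[C@@](C)(CCO)[C@H](C(=C)CO[Si](c1ccccc1)(c1ccccc1)C(C)(C)C)[C@@H](O[Si](C)(C)C(C)(C)C)/C=C(/CB1OC(C)(C)C(C)(C)O1)C(=O)OC | intermediate
23 | methyl (2Z,4S,5R,6R)-4-[(tert-butyldimethylsilyl)oxy]-5-{3-[(tert-butyldiphenylsilyl)oxy]prop-1-en-2-yl}-6-methyl-6-(2-oxoethyl)-2-[(4,4,5,5-tetramethyl-1,3,2-dioxaborolan-2-yl)methyl]octa-2,7-dienoate | C=C[C@@](C)(CC=O)[C@H](C(=C)CO[Si](c1ccccc1)(c1ccccc1)C(C)(C)C)[C@@H](O[Si](C)(C)C(C)(C)C)/C=C(/CB1OC(C)(C)C(C)(C)O1)C(=O)OC | intermediate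
24 | methyl 2-[(1R,2R,3R,4R,6S)-2-[(tert-butyldimethylsilyl)oxy]-3-{3-[(tert-butyldiphenylsilyl)oxy]prop-1-en-2-yl}-4-ethenyl-4-methyl-6-[(4,4,5,5-tetramethyl-1,3,2-dioxaborolan-2-yl)oxy]cyclohexyl]prop-2-enoate | C=C[C@@]1(C)C[C@H](OB2OC(C)(C)C(C)(C)O2)[C@@H](C(=C)C(=O)OC)[C@H](O[Si](C)(C)C(C)(C)C)[C@H]1C(=C)CO[Si](c1ccccc1)(c1ccccc1)C(C)(C)C | intermediate
25 | methyl 2-[(1R,2R,3R,4R,6S)-2-[(tert-butyldimethylsilyl)oxy]-3-{3-[(tert-butyldiphenylsilyl)oxy]prop-1-en-2-yl}-4-ethenyl-6-hydroxy-4-methylcyclohexyl]prop-2-enoate | C=C[C@@]1(C)C[C@H](O)[C@@H](C(=C)C(=O)OC)[C@H](O[Si](C)(C)C(C)(C)C)[C@H]1C(=C)CO[Si](c2ccccc2)(c2ccccc2)C(C)(C)C | intermediate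
26 | methyl (2R)-3-hydroxy-2-methylpropanoate | COC(=O)[C@H](C)CO | starting material
27 | methyl (2R)-3-[(tert-butyldimethylsilyl)oxy]-2-methylpropanoate | COC(=O)[C@H](C)CO[Si](C)(C)C(C)(C)C | intermediate
28 | (2R)-3-[(tert-butyldimethylsilyl)oxy]-2-methylpropanoic acid | OC(=O)[C@H](C)CO[Si](C)(C)C(C)(C)C | intermediate
29 | (2R)-3-[(tert-butyldimethylsilyl)oxy]-2-methylpropanoic 2,4,6-trichlorobenzoic anhydride | O=C(OC(=O)[C@H](C)CO[Si](C)(C)C(C)(C)C)c1c(Cl)cc(Cl)cc1Cl | intermediate
30 | (1S,2R,3R,4R,5R)-3-[(tert-butyldimethylsilyl)oxy]-4-{3-[(tert-butyldiphenylsilyl)oxy]prop-1-en-2-yl}-5-ethenyl-2-(3-methoxy-3-oxoprop-1-en-2-yl)-5-methylcyclohexyl (2R)-3-[(tert-butyldimethylsilyl)oxy]-2-methylpropanoate | C=C[C@@]1(C)C[C@H](OC(=O)[C@H](C)CO[Si](C)(C)C(C)(C)C)[C@@H](C(=C)C(=O)OC)[C@H](O[Si](C)(C)C(C)(C)C)[C@H]1C(=C)CO[Si](c2ccccc2)(c2ccccc2)C(C)(C)C | intermediate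
31 | (1S,2S,3R,4R,5R)-5-ethenyl-3-hydroxy-4-(3-hydroxyprop-1-en-2-yl)-2-(3-methoxy-3-oxoprop-1-en-2-yl)-5-methylcyclohexyl (2R)-3-hydroxy-2-methylpropanoate | C=C[C@@]1(C)C[C@H](OC(=O)[C@H](C)CO)[C@@H](C(=C)C(=O)OC)[C@H](O)[C@H]1C(=C)CO | intermediate
32 | (3aR,4S,6R,7R,7aR)-6-ethenyl-7-(3-hydroxyprop-1-en-2-yl)-6-methyl-3-methylidene-2-oxooctahydro-1-benzofuran-4-yl (2R)-3-hydroxy-2-methylpropanoate | C=C[C@@]1(C)C[C@H](OC(=O)[C@H](C)CO)[C@H]2C(=C)C(=O)O[C@@H]2[C@H]1C(=C)CO | target

## Step count and risk

Total: 19 steps. Longest linear sequence: 15 steps (from 6 through steps 3–15, 18 and 19).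

**Step 15 (key step).** The process most likely to go wrong is slow closure, because the ester makes the allylboronate a weak nucleophile; forcing it lets the C8 borate lactonise onto C12, and any Lewis acid added to help could instead trigger a carbonyl-ene closure onto C4=C3. The fallback turns that lactonisation into the driving force; it sets out from 23 and comes back at 25. Heating 23 in toluene at 110 °C until allylboration and lactonisation are both complete should give the trans-fused 8,12-lactone F1. LiOH in THF/H2O at 0 °C would open it to the hydroxy acid F2, and Me3SiCHN2 in toluene/MeOH would re-esterify the carboxyl group to give 25, ready for immediate acylation.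

**Step 7.** The process most likely to go wrong is formation of the other enolate geometry (C4 trans to O–B), because the dienolate of a β,γ-unsaturated ester need not follow the amine/solvent rules of simple esters; that would give the C5 epimer. The fallback moves the stereochemical lever from the enolate to the alkene; it sets out from 2 and comes back at 13. Deprotonation of 2 (n-BuLi) and methyl chloroformate would give methyl 5-[(4-methoxybenzyl)oxy]pent-2-ynoate F3. Syn addition of Me2CuLi at −78 °C would give the (Z)-enoate F4, and i-Bu2AlH reduction the (Z)-allylic alcohol F5. Steglich esterification with 9 would give the (Z)-allyl ester F6. Enolisation with Et3N in toluene/hexane would then give the ketene acetal F7 with C4 trans to O–B, whose chair rearrangement leads to the same acid 13. The (R,R)-bromoborane is used here on the premise that the facial preference of the boron enolate is unchanged.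

**Step 12.** The process most likely to go wrong is loss of alkene geometry through the aluminium allenolate, or protonation in place of alkylation if the hindered vinylalane reacts slowly with the iodomethylboronate. The fallback separates the geometry-defining step from the C–C bond formation; it sets out from 19 and comes back at 21. Syn-hydrostannation with Bu3SnH and Pd(PPh3)4 should give the α-stannyl enoate F8. Iododestannylation (I2, CH2Cl2, 0 °C) would give the α-iodo enoate F9 with retention, and Negishi coupling with IZnCH2Bpin under Pd(PPh3)4 would give 21.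

**Step 10.** The process most likely to go wrong is poor facial selectivity, since a small linear acetylide discriminates only moderately between the Felkin and anti-Felkin trajectories. The fallback replaces substrate control by reagent control; it sets out from 18 (as its mixture of C6 epimers) and comes back at 18. Dess–Martin oxidation would give the ynone F10, and reduction with (R)-2-methyl-CBS-oxazaborolidine and catecholborane at −78 °C, with the alkyne as the small group, should return the (4R)-alcohol 18.

**Step 19.** The process most likely to go wrong is incomplete lactonisation of the methyl ester, with acyl migration from O8 to the freed O6 as the competing pathway. The fallback activates C12 before O6 is released; it sets out from 30 and comes back at 32. Me3SnOH in 1,2-dichloroethane at 80 °C should cleave the methyl ester selectively to the acrylic acid F11. HF·pyridine would then remove the silyl groups to give the triol acid F12, which as a γ-hydroxy acid should close to 32 under the acidic conditions.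

## Further compounds

F1 | step 15 | (3aR,4R,5R,6R,7aS)-4-[(tert-butyldimethylsilyl)oxy]-5-{3-[(tert-butyldiphenylsilyl)oxy]prop-1-en-2-yl}-6-ethenyl-6-methyl-3-methylidenehexahydro-1-benzofuran-2(3H)-one (trans-fused 8,12-lactone) | C=C[C@@]1(C)C[C@@H]2OC(=O)C(=C)[C@H]2[C@H](O[Si](C)(C)C(C)(C)C)[C@H]1C(=C)CO[Si](c3ccccc3)(c3ccccc3)C(C)(C)C
F2 | step 15 | 2-[(1R,2R,3R,4R,6S)-2-[(tert-butyldimethylsilyl)oxy]-3-{3-[(tert-butyldiphenylsilyl)oxy]prop-1-en-2-yl}-4-ethenyl-6-hydroxy-4-methylcyclohexyl]prop-2-enoic acid | C=C[C@@]1(C)C[C@H](O)[C@@H](C(=C)C(=O)O)[C@H](O[Si](C)(C)C(C)(C)C)[C@H]1C(=C)CO[Si](c2ccccc2)(c2ccccc2)C(C)(C)C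
F3 | step 7 | methyl 5-[(4-methoxybenzyl)oxy]pent-2-ynoate | COC(=O)C#CCCOCc1ccc(OC)cc1
F4 | step 7 | methyl (2Z)-5-[(4-methoxybenzyl)oxy]-3-methylpent-2-enoate | COC(=O)/C=C(/C)CCOCc1ccc(OC)cc1
F5 | step 7 | (2Z)-5-[(4-methoxybenzyl)oxy]-3-methylpent-2-en-1-ol | OC/C=C(/C)CCOCc1ccc(OC)cc1
F6 | step 7 | (2Z)-5-[(4-methoxybenzyl)oxy]-3-methylpent-2-en-1-yl 3-{[(tert-butyldiphenylsilyl)oxy]methyl}but-3-enoate | C=C(CO[Si](c1ccccc1)(c1ccccc1)C(C)(C)C)CC(=O)OC/C=C(/C)CCOCc1ccc(OC)cc1
F7 | step 7 | boron ketene acetal of F6 with C4 trans to O–B, boron being part of the (4R,5R)-1,3-bis{[3,5-bis(trifluoromethyl)phenyl]sulfonyl}-4,5-diphenyl-1,3,2-diazaborolidin-2-yl group | C=C(CO[Si](c1ccccc1)(c1ccccc1)C(C)(C)C)/C=C(/OB1N(S(=O)(=O)c2cc(C(F)(F)F)cc(C(F)(F)F)c2)[C@H](c2ccccc2)[C@@H](c2ccccc2)N1S(=O)(=O)c1cc(C(F)(F)F)cc(C(F)(F)F)c1)OC/C=C(/C)CCOCc1ccc(OC)cc1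
F8 | step 12 | methyl (2E,4R,5R,6R)-4-[(tert-butyldimethylsilyl)oxy]-5-{3-[(tert-butyldiphenylsilyl)oxy]prop-1-en-2-yl}-6-{2-[(4-methoxybenzyl)oxy]ethyl}-6-methyl-2-(tributylstannyl)octa-2,7-dienoate | C=C[C@@](C)(CCOCc1ccc(OC)cc1)[C@H](C(=C)CO[Si](c1ccccc1)(c1ccccc1)C(C)(C)C)[C@@H](O[Si](C)(C)C(C)(C)C)/C=C(/[Sn](CCCC)(CCCC)CCCC)C(=O)OC
F9 | step 12 | methyl (2E,4R,5R,6R)-4-[(tert-butyldimethylsilyl)oxy]-5-{3-[(tert-butyldiphenylsilyl)oxy]prop-1-en-2-yl}-2-iodo-6-{2-[(4-methoxybenzyl)oxy]ethyl}-6-methylocta-2,7-dienoate | C=C[C@@](C)(CCOCc1ccc(OC)cc1)[C@H](C(=C)CO[Si](c1ccccc1)(c1ccccc1)C(C)(C)C)[C@@H](O[Si](C)(C)C(C)(C)C)/C=C(/I)C(=O)OC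
F10 | step 10 | methyl (5R,6R)-5-{3-[(tert-butyldiphenylsilyl)oxy]prop-1-en-2-yl}-6-{2-[(4-methoxybenzyl)oxy]ethyl}-6-methyl-4-oxooct-7-en-2-ynoate | C=C[C@@](C)(CCOCc1ccc(OC)cc1)[C@H](C(=C)CO[Si](c1ccccc1)(c1ccccc1)C(C)(C)C)C(=O)C#CC(=O)OC
F11 | step 19 | 2-[(1R,2R,3R,4R,6S)-2-[(tert-butyldimethylsilyl)oxy]-3-{3-[(tert-butyldiphenylsilyl)oxy]prop-1-en-2-yl}-4-ethenyl-4-methyl-6-{[(2R)-3-[(tert-butyldimethylsilyl)oxy]-2-methylpropanoyl]oxy}cyclohexyl]prop-2-enoic acid | C=C[C@@]1(C)C[C@H](OC(=O)[C@H](C)CO[Si](C)(C)C(C)(C)C)[C@@H](C(=C)C(=O)O)[C@H](O[Si](C)(C)C(C)(C)C)[C@H]1C(=C)CO[Si](c2ccccc2)(c2ccccc2)C(C)(C)C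
F12 | step 19 | 2-[(1S,2R,3R,4R,6S)-4-ethenyl-2-hydroxy-3-(3-hydroxyprop-1-en-2-yl)-6-{[(2R)-3-hydroxy-2-methylpropanoyl]oxy}-4-methylcyclohexyl]prop-2-enoic acid | C=C[C@@]1(C)C[C@H](OC(=O)[C@H](C)CO)[C@@H](C(=C)C(=O)O)[C@H](O)[C@H]1C(=C)CO
A1 | alternative 1 | (5S)-5-[(tert-butyldimethylsilyl)oxy]-3-methylcyclohex-2-en-1-one | CC1=CC(=O)C[C@@H](O[Si](C)(C)C(C)(C)C)C1
A2 | alternative 1 | tert-butyl(diphenyl)(prop-2-yn-1-yloxy)silane | C#CCO[Si](c1ccccc1)(c1ccccc1)C(C)(C)C
A3 | alternative 1 | (1R,4S,6R)-4-[(tert-butyldimethylsilyl)oxy]-8-{[(tert-butyldiphenylsilyl)oxy]methyl}-6-methylbicyclo[4.2.0]oct-7-en-2-one (cis-fused) | C1=C(CO[Si](c3ccccc3)(c3ccccc3)C(C)(C)C)[C@@H]2C(=O)C[C@@H](O[Si](C)(C)C(C)(C)C)C[C@]12C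
A4 | alternative 2 | (1S,2S,3R,4R,5R)-4-{3-[(tert-butyldiphenylsilyl)oxy]prop-1-en-2-yl}-5-ethenyl-2-ethynyl-3-hydroxy-5-methylcyclohexyl (2R)-3-[(tert-butyldiphenylsilyl)oxy]-2-methylpropanoate | C=C[C@@]1(C)C[C@H](OC(=O)[C@H](C)CO[Si](c2ccccc2)(c2ccccc2)C(C)(C)C)[C@@H](C#C)[C@H](O)[C@H]1C(=C)CO[Si](c2ccccc2)(c2ccccc2)C(C)(C)C
A5 | alternative 2 | bis(tert-butyldiphenylsilyl) ether of 32 (both primary hydroxyls silylated) | C=C[C@@]1(C)C[C@H](OC(=O)[C@H](C)CO[Si](c3ccccc3)(c3ccccc3)C(C)(C)C)[C@H]2C(=C)C(=O)O[C@@H]2[C@H]1C(=C)CO[Si](c4ccccc4)(c4ccccc4)C(C)(C)C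
A6 | alternative 3 | C10–C1 epoxide of the cycloheptane-fused trans-γ-lactone carrying the C10 methyl group, the C8 tert-butyldimethylsilyl ether and the C5 [(tert-butyldiphenylsilyl)oxy]acetyl group | C[C@]12O[C@H]1C[C@H](O[Si](C)(C)C(C)(C)C)[C@H]3CC(=O)O[C@@H]3[C@H]2C(=O)CO[Si](c4ccccc4)(c4ccccc4)C(C)(C)C
A7 | alternative 3 | ring-contracted cyclohexane-fused trans-γ-lactone with quaternary C10 bearing methyl and formyl, the C8 tert-butyldimethylsilyl ether and the C5 [(tert-butyldiphenylsilyl)oxy]acetyl group | O=C[C@@]1(C)C[C@H](O[Si](C)(C)C(C)(C)C)[C@H]2CC(=O)O[C@@H]2[C@H]1C(=O)CO[Si](c3ccccc3)(c3ccccc3)C(C)(C)C
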